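(All runs are simulated with constants of no real substance; noise was put on by code.)

Keep one balance on the first nucleophile: in a closed flask with the candidate steps listed below, each unit charged as solid stands at any moment as solid, dissolved first nucleophile, target or quenched reagent, and the sum does not move.

common to all: substrate 0.20 M
- amber: second nucleophile 0.36 M; protic impurity 4 mM; solid first nucleophile 0.30 M; run made earlier
- green: second nucleophile 0.36 M; protic impurity 4 mM; solid first nucleophile 0.80 M; run made earlier
- epsilon: second nucleophile 0.360 M; protic impurity 4.00 mM; solid first nucleophile 1.00 M; time 20 h
- zeta: second nucleophile 0.360 M; protic impurity 4.00 mM; solid first nucleophile 0.400 M; time 20 h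

| run | time / h | target / % | substrate / % |
|---|---|---|---|
| amber | 1.00 | 2.4 | 49.8 |
| amber | 2.00 | 6.9 | 25.5 |
| amber | 4.00 | 12.0 | 5.5 |
| amber | 8.00 | 14.0 | 1.1 |
| amber | 15.0 | 11.9 | 0 |
| green | 1.33 | 6.0 | 37.0 |
| green | 4.00 | 10.3 | 5.7 |
| green | 6.00 | 12.0 | 1.7 |
| green | 10.0 | 14.1 | 0.4 |
| green | 15.0 | 11.7 | 0 |

(readings scatter by 1 percentage point)

- solid, in amounts per volume of the solution: solid first nucleophile
- the earlier runs were read with a standard deviation of 1 percentage point
- candidate steps: substrate -> intermediate; first nucleophile + intermediate -> target; second nucleophile + intermediate -> other capture product; intermediate -> solvolysis product; first nucleophile + protic impurity -> quenched reagent; solid first nucleophile <-> first nucleophile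
- at the start none of the solid first nucleophile is in solution

- which of the two there is more of at the end, epsilon (target / solvolysis product)
- which of the two there is more of at the end, zeta (target / solvolysis product)
- target at the end, in percent of the substrate charged, epsilon
- target at the end, in percent of the substrate charged, zeta

Read the substrate first. Amber shows 5.5 % at 4.00 h and green 5.7 % at 4.00 h, although green holds 2.67 times the solid, so substrate loss shows no order in the solid. Then average the last two target readings: amber gives 12.9 %, green 12.9 %. No candidate step consumes target, so treat the late fall as scatter and pool the 4 readings into a capture share of 12.9 % of the substrate charged. The late target share therefore shows no order in the solid charge, so follow the dissolved first nucleophile instead: capture of the intermediate is pseudo-first-order while that concentration holds steady.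

Now define the reservoir draw, the fraction of the solid charge that ends as target or quenched reagent, taking the impurity as fully quenched. For zeta it is 7.46 %, for epsilon 2.98 %, both smaller than amber's 9.95 %. The weak link is that the draw omits the solid needed to fill the solution. Repair it from amber: amber's pooled share matches green's within the scatter on the smaller charge, so read amber's charge as covering that filling and its consumption together; zeta and epsilon charge more solid than amber. So commit to 12.9 % target in both. The remainder, 87.1 %, is shared by two unread products, and the larger of them exceeds target, but the readings do not name it.

The forecast gives 13 % for epsilon and 13 % for zeta, with solvolysis product ahead in epsilon and solvolysis product in zeta, holding that “the solution is saturated and the loading hardly matters”.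

Epsilon gives 13.0 % target and 52.5 % solvolysis product, and zeta 13.0 % and 52.5 %. At the end of zeta the dissolved first nucleophile stands at 0.100 M, which is 25.0 % of the charge, with 67.5 % of the charge still solid; add the draw of 7.46 % and the balance closes within rounding.

    substrate → intermediate (k = 0.0120 min⁻¹)
    first nucleophile + intermediate → target (k = 25.3 M⁻¹ min⁻¹)
    second nucleophile + intermediate → other capture product (k = 7.20 M⁻¹ min⁻¹)
    intermediate → solvolysis product (k = 3.56 min⁻¹)
    first nucleophile + protic impurity → quenched reagent (k = 3.74 M⁻¹ min⁻¹)
    solid first nucleophile ⇌ first nucleophile, rate k6*(cs6 - [first nucleophile]) while solid is left; crystals form when [first nucleophile] > cs6 (solubility = 0.100 M, k = 0.00906 min⁻¹)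

For the neighbour of epsilon with 1.7 M of solid, the draw is 1.76 %, leaving 98.2 % solid or dissolved. Computed, that flask keeps 98 % and gives 13.0 % target.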